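Temperature and time were what I had to weigh in these flasks, so I set them on a ladder of times, from the quickest clock to the slowest.

| flask | substrate | reagent | catalyst | temperature | remark | time |
|---|---|---|---|---|---|---|
| elm | 0.013 M | 0.030 M | 0.11 mM | 52 °C | run made earlier |  |
| ash | 0.030 M | 0.030 M | 0.11 mM | 80 °C | run made earlier |  |
| south-east | 0.020 M | 0.0300 M | 0.11 mM | 65 °C |  | 40 min |
| west | 0.020 M | 0.0300 M | 0.11 mM | 90 °C |  | 40 min |
| south-west | 0.020 M | 0.0300 M | 0.11 mM | 40 °C |  | 40 min |
| east | 0.020 M | 0.0300 M | 0.11 mM |  | at 90 °C until 20 min, from then on at 40 °C | 40 min |

| run | time / min | target / % | substrate / % |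
|---|---|---|---|
| elm | 4.00 | 27 | 76 |
| elm | 8.00 | 43 | 57 |
| elm | 12.0 | 55 | 45 |
| elm | 25.0 | 79 | 19 |
| elm | 50.0 | 92 | 7 |
| ash | 1.00 | 21 | 78 |
| ash | 2.00 | 32 | 70 |
| ash | 3.00 | 39 | 59 |
| ash | 6.00 | 54 | 45 |
| ash | 12.0 | 63 | 31 |

(readings scatter by 1.5 percentage points)

- the best flask by amount of target, in percent of the substrate charged; "all alike" if 1.5 percentage points covers them all (south-east / west / south-west / east / all alike)
- amount of target at the end, in percent of the substrate charged, south-east
- amount of target at the end, in percent of the substrate charged, west
- amount of target at the end, in percent of the substrate charged, south-west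
- amount of target at the end, in percent of the substrate charged, east



1. From the elm run at 8.00 min, with substrate at 57%, and allowing for the reagent spent, I read a rate constant of 2.62 /M/min. From the first ash reading, taken because the later ash readings slow down, I read 9.40 /M/min; both carry the scatter.

2. Taking one constant factor per degree between those readings, I put the constant at 4.74 /M/min for south-east, 14.8 /M/min for west and 1.51 /M/min for south-west.

3. My yardstick was the start half-life, the time in which substrate would halve with [reagent] held at its charge, a pseudo-first-order view: 4.88 min in south-east.

4. West came first on the ladder at 1.56 min, and south-west came last at 15.3 min, still shorter than the 40 min allowed.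

5. Since [reagent] falls along with [substrate], I reckoned the drawdown through, which left 5.57% of the substrate in south-east and 28.6% in south-west. The forecast's own figure for south-east was 92% conversion, against my 94.4%.

6. A further rung showed in the balance of target and substrate, which read 99.0% at the last elm reading but 94.0% at the last ash reading, both with their scatter. I therefore backed south-east, which has 8.20 start half-lives at a temperature below that of ash.

7. The forecast named south-east, with 86% for south-east, 58% for west, 69% for south-west and 72% for east, on the ground that “hot target loss and/or catalyst decay begins near 80 °C”.

8. The flasks gave 85.8% in south-east, 54.5% in west, 70.6% in south-west and 70.4% in east, so south-east stood best.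

    substrate + reagent → uncatalysed product (k = 0.00660 /M/s, Ea = 89.0 kJ/mol)
    target ⇌ isomer of the product (K = 2.70, k = 1.17 × 10⁻⁴ /s, Ea = 104 kJ/mol, ΔH = −57.0 kJ/mol)
    substrate + reagent + catalyst ⇌ target + catalyst, rate k3*[substrate]*[reagent]*[catalyst] forward; the back reaction follows from the equilibrium constant (K = 169 /M, k = 1780 /M²/s, Ea = 39.0 kJ/mol, ΔH = −66.0 kJ/mol)
    (constants at 90 °C)

In south-east, substrate ended at 11.7% against my 5.57%, and its half-life by the forward rate to target alone was 7.2 min at 5.21 min, a value for a later moment than my 4.88 min for the start. The relaxation half-life of target and isomer of the product in south-east, by that step alone and both ways together, was 19.2 h, far longer than that forward half-life and long against the 40 min, and south-east held 1.51% of isomer of the product at the end.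

For the neighbour of south-east with 4.4 × 10⁻⁵ M of catalyst, its other charges and its time held, I took the rate as proportional to catalyst, so that the start half-life became 12.2 min and the same drawdown left 22.7% of the substrate. The computed neighbour held 25.6% of substrate and 71.4% of target.

All runs were generated by integration on assumed constants.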